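**Strategy**

The chain is cut at the C10–C11 single bond, beside the cis C11=C12 olefin of the (11Z,13E)-diene. This two-carbon cis-vinylene, lying between the C10 methylene and the trans C13=C14 olefin, is acetylene in disguise: in one three-component operation an (E)-alkenyl cuprate (C13–C20, carrying C15) adds syn to acetylene, forging C12–C13 and fixing 11Z, and the resulting dienyl cuprate is allylated by a (5Z,8Z)-allylic bromide (C1–C10) that already bears the silylated acylphloroglucinol ring, closing C10–C11. The precursors are an enantiopure vinyl iodide from methyl (S)-glycidate and a bromide from Hoesch acylation, skipped-diyne coupling and semihydrogenation; fluoride desilylation ends the route.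

Key step: step 10

Remark: chain carbons are numbered C1 (ketone carbon) to C20 (methyl); TBS = tert-butyldimethylsilyl; the copper reagents of steps 6 and 10 are assumed to be lithium diorganocuprates R2CuLi.

**Route**

Step 1
Reactants: 1 phloroglucinol (benzene-1,3,5-triol); 2 hex-5-ynenitrile
Product: 4 1-(2,4,6-trihydroxyphenyl)hex-5-yn-1-one, via ketiminium chloride 3 (not isolated)
Conditions: ZnCl2, HCl (g), Et2O, 0 °C; then H2O, reflux
Reagents that add atoms: water, O
Why: Houben–Hoesch acylation, in which the HCl-activated nitrile attacks the symmetric, threefold-activated ring once (the iminium salt 3 deactivates it against a second attack) and hydrolysis releases the ketone, while the unactivated terminal alkyne is expected to be inert to HCl in ether at 0 °C.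

Step 2
Reactants: 4 1-(2,4,6-trihydroxyphenyl)hex-5-yn-1-one
Product: 5 1-[2,4,6-tris(tert-butyldimethylsilyloxy)phenyl]hex-5-yn-1-one
Conditions: TBSCl (excess), imidazole, DMAP (cat.), DMF, rt to 40 °C
Reagents that add atoms: tert-butyldimethylsilyl chloride (TBSCl), CC(C)(C)[Si](C)(C)Cl
Why: Standard silyl ether formation (silyl chloride/imidazole), in which excess reagent, DMAP and gentle warming should also silylate the two hydrogen-bonded ortho hydroxyls, leaving a ketone with no acidic O–H for the later cuprate step.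

Step 3
Reactants: 5 1-[2,4,6-tris(tert-butyldimethylsilyloxy)phenyl]hex-5-yn-1-one; 6 4-chlorobut-2-yn-1-ol
Product: 8 10-hydroxy-1-[2,4,6-tris(tert-butyldimethylsilyloxy)phenyl]deca-5,8-diyn-1-one, via 4-iodobut-2-yn-1-ol 7 (not isolated)
Conditions: CuI, NaI, K2CO3, DMF, rt
Reagents that add atoms: none
Why: Copper-mediated sp–sp3 coupling of a terminal alkyne with a propargylic halide (after Finkelstein exchange to iodide 7), in which the copper acetylide of 5 displaces iodide by SN2 without allene formation to give the skipped diyne (C6–C7 bond) under conditions that leave the hindered ketone untouched.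

Step 4
Reactants: 8 10-hydroxy-1-[2,4,6-tris(tert-butyldimethylsilyloxy)phenyl]deca-5,8-diyn-1-one
Product: 9 (5Z,8Z)-10-hydroxy-1-[2,4,6-tris(tert-butyldimethylsilyloxy)phenyl]deca-5,8-dien-1-one
Conditions: H2 (1 atm), Pd/CaCO3 poisoned with Pb(OAc)2 (Lindlar catalyst), quinoline, EtOAc, rt
Reagents that add atoms: none
Why: Lindlar semihydrogenation delivers hydrogen syn to each alkyne on the poisoned palladium surface, setting 5Z and 8Z and stopping at the alkene, while ketone and silyl ethers are inert.

Step 5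
Reactants: 9 (5Z,8Z)-10-hydroxy-1-[2,4,6-tris(tert-butyldimethylsilyloxy)phenyl]deca-5,8-dien-1-one
Product: 10 (5Z,8Z)-10-bromo-1-[2,4,6-tris(tert-butyldimethylsilyloxy)phenyl]deca-5,8-dien-1-one
Conditions: CBr4, PPh3, CH2Cl2, −20 to 0 °C
Reagents that add atoms: carbon tetrabromide, BrC(Br)(Br)Br
Why: Appel bromination, in which the alkoxyphosphonium salt of the primary allylic alcohol is displaced by bromide in a direct SN2 reaction under neutral conditions, so neither allylic transposition nor Z to E isomerisation is expected.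

Step 6
Reactants: 11 ethyllithium; 12 acetylene; 13 methyl (2S)-oxirane-2-carboxylate (methyl (S)-glycidate)
Product: 16 methyl (2S,4Z)-2-hydroxyhept-4-enoate, via lithium diethylcuprate 14 (not isolated), via lithium di[(Z)-but-1-enyl]cuprate 15 (not isolated)
Conditions: CuBr·SMe2 (0.5 equiv per EtLi), Et2O, −40 °C; acetylene (1 equiv per ethyl), −50 to −25 °C; then 13, −78 to −20 °C; aq. NH4Cl
Reagents that add atoms: none
Why: Carbocupration of acetylene, in which the ethyl–copper bonds of 14 add syn across acetylene to give the Z-butenyl cuprate 15 (this fixes 17Z of the target), followed by cuprate opening of the glycidic ester by SN2 at its unsubstituted C3, which leaves the C2 stereocentre (the future C15) untouched as S.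

Step 7
Reactants: 16 methyl (2S,4Z)-2-hydroxyhept-4-enoate
Product: 17 methyl (2S,4Z)-2-(tert-butyldimethylsilyloxy)hept-4-enoate
Conditions: TBSCl, imidazole, DMF, rt
Reagents that add atoms: tert-butyldimethylsilyl chloride (TBSCl), CC(C)(C)[Si](C)(C)Cl
Why: Silyl ether formation on a secondary α-hydroxy ester with silyl chloride/imidazole, a base too mild to epimerise C2.

Step 8
Reactants: 17 methyl (2S,4Z)-2-(tert-butyldimethylsilyloxy)hept-4-enoate
Product: 18 (2S,4Z)-2-(tert-butyldimethylsilyloxy)hept-4-enal
Conditions: i-Bu2AlH, CH2Cl2, −78 °C; then aq. potassium sodium tartrate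
Reagents that add atoms: none
Why: Partial reduction of an ester with i-Bu2AlH at −78 °C, where the tetrahedral aluminium hemiacetal, stabilised by the neighbouring silyloxy group, should survive until work-up and so give the aldehyde without over-reduction or epimerisation.

Step 9
Reactants: 18 (2S,4Z)-2-(tert-butyldimethylsilyloxy)hept-4-enal
Product: 19 tert-butyl{[(1E,3S,5Z)-1-iodoocta-1,5-dien-3-yl]oxy}dimethylsilane
Conditions: CrCl2, CHI3, THF, 0 °C to rt
Reagents that add atoms: iodoform, IC(I)I
Why: Takai olefination, in which the geminal dichromium species formed from iodoform and divalent chromium adds to the aldehyde and eliminates to the E-vinyl iodide (13E of the target) under non-basic conditions that should not epimerise the α-stereocentre.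

Step 10
Reactants: 19 tert-butyl{[(1E,3S,5Z)-1-iodoocta-1,5-dien-3-yl]oxy}dimethylsilane; 12 acetylene; 10 (5Z,8Z)-10-bromo-1-[2,4,6-tris(tert-butyldimethylsilyloxy)phenyl]deca-5,8-dien-1-one
Product: 23 (5Z,8Z,11Z,13E,15S,17Z)-15-(tert-butyldimethylsilyloxy)-1-[2,4,6-tris(tert-butyldimethylsilyloxy)phenyl]icosa-5,8,11,13,17-pentaen-1-one, via alkenyllithium 20 (not isolated), via lithium dialkenylcuprate 21 (not isolated), via lithium bis(dienyl)cuprate 22 (not isolated)
Conditions: t-BuLi (2 equiv), Et2O, −78 °C; CuBr·SMe2 (0.5 equiv), −40 °C; acetylene (1 equiv per alkenyl), −40 to −20 °C; then 10 (1 equiv per dienyl), THF, −78 to −20 °C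
Reagents that add atoms: none
Why: Iodine–lithium exchange with retention gives the E-alkenyllithium 20 and, with half an equivalent of CuBr·SMe2, the homocuprate 21, whose alkenyl–copper bonds add syn across acetylene (carbocupration) to forge C12–C13 and place copper on C11 cis to the new substituent; the sp2 C11–Cu bond of the dienyl cuprate 22 is then allylated by bromide 10 with retention, forming C10–C11. The closest known reaction types are the carbocupration of acetylene by lithium dialkenylcuprates to (1Z,3E)-dienyl cuprates and the allylation of Z-alkenyl cuprates to skipped dienes. No ring is closed and no stereocentre is created: C15 (S) is carried unchanged from 19, 11Z is fixed by the syn addition, and 13E, 17Z, 5Z and 8Z come from the precursors. The step needs a single acetylene insertion, secured by metering one equivalent of gas per alkenyl ligand and by the lower reactivity of the dienyl cuprate at −20 °C, and attack at the primary C10 instead of C8, favoured because C10 is the unhindered terminus whereas C8 carries the C7 chain, with 8Z kept because alkenyl–allyl reductive elimination from trivalent copper at low temperature should outrun isomerisation of the allyl unit. The ketone should survive because it is flanked by two ortho silyloxy groups and cuprates are weakly basic and add slowly to hindered ketones. Both dienyl ligands of 22 can be delivered to the reactive allylic bromide, so two molecules of 19 and of 10 are joined per copper.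

Step 11
Reactants: 23 (5Z,8Z,11Z,13E,15S,17Z)-15-(tert-butyldimethylsilyloxy)-1-[2,4,6-tris(tert-butyldimethylsilyloxy)phenyl]icosa-5,8,11,13,17-pentaen-1-one
Product: 24 (5Z,8Z,11Z,13E,15S,17Z)-15-hydroxy-1-(2,4,6-trihydroxyphenyl)icosa-5,8,11,13,17-pentaen-1-one
Conditions: TBAF, AcOH, THF, 0 °C to rt, under argon
Reagents that add atoms: none
Why: Fluoride-mediated desilylation should cleave the three aryl silyl ethers and the secondary allylic silyl ether in one operation, the acetic acid buffer avoiding both strong base (isomerisation of the skipped polyene) and strong acid (ionisation of the dienylic C15 alcohol).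

**Compound list**

1 | phloroglucinol (benzene-1,3,5-triol) | Oc1cc(O)cc(O)c1 | starting material
2 | hex-5-ynenitrile | C#CCCCC#N | starting material
3 | 1-(2,4,6-trihydroxyphenyl)hex-5-yn-1-iminium chloride | C#CCCCC(=[NH2+])c1c(O)cc(O)cc1O.[Cl-] | intermediate
4 | 1-(2,4,6-trihydroxyphenyl)hex-5-yn-1-one | C#CCCCC(=O)c1c(O)cc(O)cc1O | intermediate
5 | 1-[2,4,6-tris(tert-butyldimethylsilyloxy)phenyl]hex-5-yn-1-one | C#CCCCC(=O)c1c(O[Si](C)(C)C(C)(C)C)cc(O[Si](C)(C)C(C)(C)C)cc1O[Si](C)(C)C(C)(C)C | intermediate
6 | 4-chlorobut-2-yn-1-ol | OCC#CCCl | starting material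
7 | 4-iodobut-2-yn-1-ol | OCC#CCI | intermediate
8 | 10-hydroxy-1-[2,4,6-tris(tert-butyldimethylsilyloxy)phenyl]deca-5,8-diyn-1-one | OCC#CCC#CCCCC(=O)c1c(O[Si](C)(C)C(C)(C)C)cc(O[Si](C)(C)C(C)(C)C)cc1O[Si](C)(C)C(C)(C)C | intermediate
9 | (5Z,8Z)-10-hydroxy-1-[2,4,6-tris(tert-butyldimethylsilyloxy)phenyl]deca-5,8-dien-1-one | OC/C=C\C/C=C\CCCC(=O)c1c(O[Si](C)(C)C(C)(C)C)cc(O[Si](C)(C)C(C)(C)C)cc1O[Si](C)(C)C(C)(C)C | intermediate
10 | (5Z,8Z)-10-bromo-1-[2,4,6-tris(tert-butyldimethylsilyloxy)phenyl]deca-5,8-dien-1-one | BrC/C=C\C/C=C\CCCC(=O)c1c(O[Si](C)(C)C(C)(C)C)cc(O[Si](C)(C)C(C)(C)C)cc1O[Si](C)(C)C(C)(C)C | intermediate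
11 | ethyllithium | [Li]CC | starting material
12 | acetylene | C#C | starting material
13 | methyl (2S)-oxirane-2-carboxylate (methyl (S)-glycidate) | COC(=O)[C@@H]1CO1 | starting material
14 | lithium diethylcuprate | [Li+].CC[Cu-]CC | intermediate
15 | lithium di[(Z)-but-1-en-1-yl]cuprate | [Li+].CC/C=C\[Cu-]/C=C\CC | intermediate
16 | methyl (2S,4Z)-2-hydroxyhept-4-enoate | CC/C=C\C[C@H](O)C(=O)OC | intermediate
17 | methyl (2S,4Z)-2-(tert-butyldimethylsilyloxy)hept-4-enoate | CC/C=C\C[C@H](O[Si](C)(C)C(C)(C)C)C(=O)OC | intermediate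
18 | (2S,4Z)-2-(tert-butyldimethylsilyloxy)hept-4-enal | CC/C=C\C[C@H](O[Si](C)(C)C(C)(C)C)C=O | intermediate
19 | tert-butyl{[(1E,3S,5Z)-1-iodoocta-1,5-dien-3-yl]oxy}dimethylsilane | CC/C=C\C[C@H](O[Si](C)(C)C(C)(C)C)/C=C/I | intermediate
20 | [(1E,3S,5Z)-3-(tert-butyldimethylsilyloxy)octa-1,5-dien-1-yl]lithium | CC/C=C\C[C@H](O[Si](C)(C)C(C)(C)C)/C=C/[Li] | intermediate
21 | lithium bis[(1E,3S,5Z)-3-(tert-butyldimethylsilyloxy)octa-1,5-dien-1-yl]cuprate | [Li+].CC/C=C\C[C@H](O[Si](C)(C)C(C)(C)C)/C=C/[Cu-]/C=C/[C@@H](O[Si](C)(C)C(C)(C)C)C/C=C\CC | intermediate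
22 | lithium bis[(1Z,3E,5S,7Z)-5-(tert-butyldimethylsilyloxy)deca-1,3,7-trien-1-yl]cuprate | [Li+].CC/C=C\C[C@H](O[Si](C)(C)C(C)(C)C)/C=C/C=C\[Cu-]\C=C/C=C/[C@@H](O[Si](C)(C)C(C)(C)C)C/C=C\CC | intermediate
23 | (5Z,8Z,11Z,13E,15S,17Z)-15-(tert-butyldimethylsilyloxy)-1-[2,4,6-tris(tert-butyldimethylsilyloxy)phenyl]icosa-5,8,11,13,17-pentaen-1-one | CC/C=C\C[C@H](O[Si](C)(C)C(C)(C)C)/C=C/C=C\C/C=C\C/C=C\CCCC(=O)c1c(O[Si](C)(C)C(C)(C)C)cc(O[Si](C)(C)C(C)(C)C)cc1O[Si](C)(C)C(C)(C)C | intermediate
24 | (5Z,8Z,11Z,13E,15S,17Z)-15-hydroxy-1-(2,4,6-trihydroxyphenyl)icosa-5,8,11,13,17-pentaen-1-one | CC/C=C\C[C@H](O)/C=C/C=C\C/C=C\C/C=C\CCCC(=O)c1c(O)cc(O)cc1O | target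

**Step count**

Total steps: 11. Longest linear sequence: 7 steps (steps 1 to 5, then 10 and 11); the vinyl iodide branch (steps 6 to 9) joins at step 10.

**Steps most likely to fail, with fallbacks**

1. Step 10. The dienyl cuprate may attack the allylic bromide at C8 instead of C10, the 8Z olefin may isomerise through an allyl-copper intermediate, or acetylene uptake may be incomplete or go beyond one insertion. The fallback makes the same C10–C11 bond by copper acetylide chemistry. It sets out from vinyl iodide 19 and uses bromide 10. Sonogashira coupling of 19 with ethynyltrimethylsilane (Pd(PPh3)4, CuI, Et3N, rt) should give tert-butyldimethyl{[(3E,5S,7Z)-1-(trimethylsilyl)deca-3,7-dien-1-yn-5-yl]oxy}silane F1. K2CO3 in MeOH should then free the terminal alkyne, tert-butyl{[(3E,5S,7Z)-deca-3,7-dien-1-yn-5-yl]oxy}dimethylsilane F2. Coupling of F2 with allylic bromide 10 (CuI, K2CO3, DMF, rt) should give (5Z,8Z,13E,15S,17Z)-15-(tert-butyldimethylsilyloxy)-1-[2,4,6-tris(tert-butyldimethylsilyloxy)phenyl]icosa-5,8,13,17-tetraen-11-yn-1-one F3. Cis reduction of the conjugated enyne (zinc activated with Cu(OAc)2 and AgNO3 in aqueous methanol, Boland reduction) sets 11Z and comes back to the route at 23.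

2. Step 3. During the long carbonate-mediated coupling the aryl silyl ethers may be lost or transferred to the primary alkoxide of 6, and the freed phenoxide may then be O-propargylated. The fallback runs the coupling on base-stable acetals and installs the silyl groups afterwards. It sets out from triphenol 4. MOMCl and NaH in DMF should give 1-[2,4,6-tris(methoxymethoxy)phenyl]hex-5-yn-1-one F4. The coupling with 6 under the conditions of step 3 (by way of 7) should give 10-hydroxy-1-[2,4,6-tris(methoxymethoxy)phenyl]deca-5,8-diyn-1-one F5. HCl in MeOH at 50 °C, which the skipped diyne tolerates, should remove the acetals to 10-hydroxy-1-(2,4,6-trihydroxyphenyl)deca-5,8-diyn-1-one F6. Excess TBSCl and imidazole should give 10-(tert-butyldimethylsilyloxy)-1-[2,4,6-tris(tert-butyldimethylsilyloxy)phenyl]deca-5,8-diyn-1-one F7. PPTS in MeOH at 0 °C should cleave only the primary alkyl silyl ether, the aryl silyl ethers being the more acid-stable, and the sequence comes back to the route at 8.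

3. Step 6. Opening of the epoxide by the thermally fragile Z-alkenyl cuprate may be slow, so that decomposition of the cuprate or attack at the ester competes. The fallback builds the 4Z olefin by a Wittig reaction instead. It sets out from glycidate 13. Vinylmagnesium bromide with catalytic CuI (THF, −78 to −40 °C) should open the epoxide at C3 to methyl (2S)-2-hydroxypent-4-enoate F8. TBSCl and imidazole should give methyl (2S)-2-(tert-butyldimethylsilyloxy)pent-4-enoate F9. Ozonolysis (O3, CH2Cl2, −78 °C; then PPh3) should give methyl (2S)-2-(tert-butyldimethylsilyloxy)-4-oxobutanoate F10. A salt-free Wittig reaction with propylidenetriphenylphosphorane F11 (from n-propyltriphenylphosphonium bromide and NaN(SiMe3)2, THF, −78 °C) should give the Z-olefin and comes back to the route at 17.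

**Further compounds**

F1 | step 10 | tert-butyldimethyl{[(3E,5S,7Z)-1-(trimethylsilyl)deca-3,7-dien-1-yn-5-yl]oxy}silane | CC/C=C\C[C@H](O[Si](C)(C)C(C)(C)C)/C=C/C#C[Si](C)(C)C
F2 | step 10 | tert-butyl{[(3E,5S,7Z)-deca-3,7-dien-1-yn-5-yl]oxy}dimethylsilane | CC/C=C\C[C@H](O[Si](C)(C)C(C)(C)C)/C=C/C#C
F3 | step 10 | (5Z,8Z,13E,15S,17Z)-15-(tert-butyldimethylsilyloxy)-1-[2,4,6-tris(tert-butyldimethylsilyloxy)phenyl]icosa-5,8,13,17-tetraen-11-yn-1-one | CC/C=C\C[C@H](O[Si](C)(C)C(C)(C)C)/C=C/C#CC/C=C\C/C=C\CCCC(=O)c1c(O[Si](C)(C)C(C)(C)C)cc(O[Si](C)(C)C(C)(C)C)cc1O[Si](C)(C)C(C)(C)C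
F4 | step 3 | 1-[2,4,6-tris(methoxymethoxy)phenyl]hex-5-yn-1-one | C#CCCCC(=O)c1c(OCOC)cc(OCOC)cc1OCOC
F5 | step 3 | 10-hydroxy-1-[2,4,6-tris(methoxymethoxy)phenyl]deca-5,8-diyn-1-one | OCC#CCC#CCCCC(=O)c1c(OCOC)cc(OCOC)cc1OCOC
F6 | step 3 | 10-hydroxy-1-(2,4,6-trihydroxyphenyl)deca-5,8-diyn-1-one | OCC#CCC#CCCCC(=O)c1c(O)cc(O)cc1O
F7 | step 3 | 10-(tert-butyldimethylsilyloxy)-1-[2,4,6-tris(tert-butyldimethylsilyloxy)phenyl]deca-5,8-diyn-1-one | CC(C)(C)[Si](C)(C)OCC#CCC#CCCCC(=O)c1c(O[Si](C)(C)C(C)(C)C)cc(O[Si](C)(C)C(C)(C)C)cc1O[Si](C)(C)C(C)(C)C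
F8 | step 6 | methyl (2S)-2-hydroxypent-4-enoate | C=CC[C@H](O)C(=O)OC
F9 | step 6 | methyl (2S)-2-(tert-butyldimethylsilyloxy)pent-4-enoate | C=CC[C@H](O[Si](C)(C)C(C)(C)C)C(=O)OC
F10 | step 6 | methyl (2S)-2-(tert-butyldimethylsilyloxy)-4-oxobutanoate | O=CC[C@H](O[Si](C)(C)C(C)(C)C)C(=O)OC
F11 | step 6 | propylidenetriphenylphosphorane | CCC=P(c1ccccc1)(c1ccccc1)c1ccccc1
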